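(The earlier runs and the new flask stem from a simulated flask for an exercise; scatter was added.)

| flask | substrate | coupling partner | free catalyst | remark | time |
|---|---|---|---|---|---|
| larch | 0.050 M | 0.15 M | 1 mM | run made earlier |  |
| birch | 0.050 M | 0.15 M | 0.50 mM | run made earlier |  |
| elm | 0.050 M | 0.15 M | 2 mM | run made earlier |  |
| cedar | 0.025 M | 0.15 M | 1 mM | run made earlier |  |
| north-west | 0.050 M | 0.150 M | 1.0 mM | a closed flask charged with all of it at once and left for 25 h | 25 h |
| south-west | 0.050 M | 0.150 M | 1.0 mM | one stirred flow tank at steady state, fed with the mixture as stated, mean residence time 25 h |  |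
| east | 0.050 M | 0.150 M (fed, over 20.0 h) | 1.0 mM | all but coupling partner at the start; coupling partner goes in evenly over 20.0 h, the run ends at 25 h | 25 h |
| south | 0.050 M (fed, over 20.0 h) | 0.150 M | 1.0 mM | all but substrate at the start; substrate goes in evenly over 20.0 h, the run ends at 25 h | 25 h |

| run | time / h | product / % |
|---|---|---|
| larch | 4.00 | 10 |
| larch | 8.00 | 18 |
| larch | 12.0 | 24 |
| larch | 15.0 | 27 |
| larch | 20.0 | 32 |
| larch | 25.0 | 43 |
| birch | 1.00 | 4 |
| birch | 3.00 | 5 |
| birch | 5.00 | 8 |
| birch | 8.00 | 11 |
| birch | 12.0 | 15 |
| birch | 15.0 | 20 |
| elm | 2.50 | 13 |
| elm | 5.00 | 21 |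
| elm | 8.00 | 30 |
| elm | 10.0 | 33 |
| elm | 12.0 | 37 |
| elm | 15.0 | 43 |
| cedar | 1.33 | 4 |
| cedar | 4.00 | 13 |
| cedar | 8.00 | 25 |
| cedar | 10.0 | 27 |
| cedar | 15.0 | 39 |

(scatter of a reading: 1.5 percentage points)

- the stated concentrations are those of everything mixed, before any reaction; amounts are the same in each set-up
- what was read earlier has a scatter of 1.5 percentage points, one standard deviation
- the feed brings no volume worth counting
- the earlier runs were made in a closed, stirred flask

- the set-up with the highest amount of product at the outlet or at the end, in percent of the substrate put in ("none" if the first two lie within 2 percentage points) (north-west / south-west / east / south / none)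
- amount of product at the outlet or at the end, in percent of the substrate put in, north-west
- amount of product at the outlet or at the end, in percent of the substrate put in, south-west
- amount of product at the outlet or at the end, in percent of the substrate put in, east
- amount of product at the outlet or at the end, in percent of the substrate put in, south

1. The closed flask north-west holds the larch charge, so the larch reading of 43% at 25.0 h looks like the answer. But the larch readings rose 11 percentage points over their last 5.00 h, while the 5.00 h before gave 5 points.

2. Elm has twice the free catalyst of larch, and it reads 33% at 10.0 h where larch reads 32% at 20.0 h. So I take a reading to follow free catalyst times time. The elm reading at 12.0 h then stands for 24.0 h at 1.0 mM.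

3. That elm reading of 37% gives k = 0.0193 h⁻¹. Here k, which carries the scatter of that one reading, is my pseudo-first-order constant, the fraction of the remaining substrate that reacts per hour at 1.0 mM of free catalyst.

4. North-west lies 1.00 h beyond that point, so I compute the correction alone: k times the unreacted share times that time, 1.2 points. My north-west figure is 38.2%. The larch reading stands higher by 4.8 points, against a scatter of 1.5 points, and I keep my figure.

5. With the same k, and with y the product share and t the mean residence time, I reckon for the tank south-west y = kt/(1 + kt) = 32.5%. In south the substrate stays 15.0 h on average, which gives 25.1%. The order in coupling partner is untested, so I give east no figure. Of the three I reckon, north-west stands highest, so I put it first.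

6. The forecast names north-west, with 39% (36% to 43%) for north-west, 29% (25% to 33%) for south-west, 27% (21% to 37%) for east and 27% (22% to 32%) for south. Its ground for the tank is “The stirred tank runs entirely at outlet conditions”. Its tank figure is lower than mine, and its south figure is higher.

7. The flasks give north-west as best: north-west 39.7%, south-west 30.1%, east 30.6%, south 30.4%. The forecast's choice would fail if the lead over east fell inside 2 points; it stands at 9.1 points.

    catalyst intermediate D ⇌ catalyst intermediate E (K = 0.370, k = 0.870 min⁻¹)
    catalyst intermediate C ⇌ released group + catalyst intermediate D (K = 0.0310 M, k = 0.980 min⁻¹)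
    substrate + catalyst intermediate B ⇌ catalyst intermediate C (K = 27.0 M⁻¹, k = 370 M⁻¹ min⁻¹)
    catalyst intermediate A ⇌ catalyst intermediate B (K = 0.360, k = 0.810 min⁻¹)
    coupling partner + free catalyst ⇌ catalyst intermediate A (K = 1.10 M⁻¹, k = 6.20 M⁻¹ min⁻¹)
    2 catalyst intermediate A ⇌ resting dimer (K = 980 M⁻¹, k = 46.0 M⁻¹ min⁻¹)
    catalyst intermediate E → free catalyst + product (k = 0.830 min⁻¹)

North-west has not come to rest: 60.2% of the substrate charged is still there at 25 h. Its result gives a k of 0.0202 h⁻¹, beside my 0.0193 h⁻¹. Carried to 250 h, my k gives 99.2%, but north-west left that long gives 92.0%. That is 52 points more product than at 25 h, and the k over the long span is 0.0101 h⁻¹, half the earlier one. Even then, product stands 8.00% short of the substrate charged.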